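Over 2.0 d I let a racemate of left-handed and right-handed substrate stand under held gas with the single-handed free catalyst, hoping for a kinetic resolution that leaves right-handed substrate in excess.

| setting | amber | teal | flask |
|---|---|---|---|
| left-handed substrate | 0.55 M | 2.2 M | 1.1 M |
| right-handed substrate | 0.55 M | 2.2 M | 1.1 M |
| gas | 120 mM (held) | 120 mM (held) | 120 mM (held) |
| free catalyst | 88 mM | 88 mM | 88 mM |
| remark | run made earlier | run made earlier |  |
| time |  |  | 2.0 d |

| run | time / h | right-handed substrate / % | left-handed substrate / % | left-handed product / % |
|---|---|---|---|---|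
| amber | 6.00 | 43.2 | 1.1 | 47.8 |
| amber | 12.0 | 40.7 | 0.1 | 50.1 |
| amber | 20.0 | 36.1 | 0 | 49.9 |
| amber | 25.0 | 34.0 | 0.2 | 50.1 |
| amber | 30.0 | 31.9 | 0.2 | 50.2 |
| amber | 40.0 | 28.3 | 0.2 | 50.1 |
| teal | 3.00 | 49.2 | 29.7 | 19.2 |
| teal | 5.00 | 48.7 | 19.8 | 30.3 |
| teal | 8.00 | 48.0 | 9.0 | 40.1 |
| teal | 15.0 | 45.7 | 0.5 | 49.1 |
| teal | 25.0 | 42.8 | 0.1 | 50.0 |
| teal | 40.0 | 39.6 | 0.2 | 50.4 |

(each reading ± 0.5 percentage points)

- whether the excess of right-handed substrate over left-handed substrate among what is left of the two reaches 80% by 2.0 d (yes / no)
- the highest excess of right-handed substrate over left-handed substrate among what is left of the two up to 2.0 d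

- free catalyst is single-handed; left-handed substrate and right-handed substrate are mirror images of each other, charged as a racemate, each of them at the stated concentration
- at the start none of the gas is in solution

Free catalyst was charged in the smallest amount, so I wrote its balance. If each catalyst binds one substrate, c(free catalyst) over both substrate charges gives 4.00% in this flask, the hiding ceiling: the largest share of the charged substrate that can sit bound on the catalyst.

In the amber run the ceiling was 8.00%. The readings there missed 7.90% at 6.00 h, which fits it, but 21.4% at 40.0 h, which is more than the catalyst can hide. So right-handed substrate was leaving for something unread, while left-handed product stayed flat at 50.1%. Right-handed substrate still read 28.3% there and 39.6% in the teal run, while left-handed substrate read 0.2% and 0.2%, so I expected the excess in this flask to come close to complete.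

The forecast said yes, with a top of 99.8%, holding that “left-handed substrate should be gone by about 10 h”.

The flask gave yes, with a top of 100%.

    partner + catalyst intermediate B → free catalyst + right-handed product (k = 1.30 M⁻¹ h⁻¹)
    free catalyst + left-handed substrate ⇌ catalyst intermediate A (K = 2.70 M⁻¹, k = 360 M⁻¹ h⁻¹)
    gas ⇌ partner, rate k3*(csat - [partner]) (kL = 200 h⁻¹)
    partner + catalyst intermediate A → free catalyst + left-handed product (k = 58.0 M⁻¹ h⁻¹)
    free catalyst + right-handed substrate ⇌ catalyst intermediate B (K = 1.70 M⁻¹, k = 49.0 M⁻¹ h⁻¹)
    partner ⇌ dormant form (K = 16.0, k = 0.290 h⁻¹)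

The excess in the flask reached 80% after 0.239 d. At 2.00 d the excess of 100% stood on 30.9% of right-handed substrate in percent of the whole charge, with left-handed substrate at 0%. Catalyst intermediate B then held 53.5% of the catalyst, which is 2.14% of the charge, under the ceiling of 4.00%. Right-handed product stood above that ceiling, at 17.0%.

The numbers in the tables stem from a simulated flask with made-up constants, noise included.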